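**Plan**

1. Cuts: once the acetate on O2 of ring A and the two benzyl groups of ring B are removed, ring A is opened at C3–C4 and C5–C6. This works because C3 (Cl), C2 (O), C1 (ester carbon) and C6 (propyl) of ring A stand in the same order as C3, C4, C5 and C6 of a 3-chloro-4-oxy-6-propyl-2-pyrone-5-carboxylate, so only the C4(OMe)–C5(H) pair has to come from 1,1-dimethoxyethene.
2. The pyrone is cut at O1–C2 and C4–C5 into malonyl dichloride and an aryl 3-oxohexanoate. The aryl ester C–O bond of that keto ester leads back to the ring B phenol and butanoyl Meldrum's acid.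
3. Forward: ring B comes from olivetolic acid and is protected (steps 1–4). The depside C–O bond is made first, as an unhindered β-keto ester (steps 5–6). The pyrone ring is closed, chlorinated at C3 and acetylated (steps 7–9), ring A then arises from the pyrone (step 10), and two deprotections finish the route (steps 11–12).
4. Stereochemistry: the target has no stereocentre. The two bridgehead centres of the cycloadduct are transient and vanish when CO2 is lost.

Key step: step 10

Remark: 1,1-dimethoxyethene 20 is taken as a purchased reagent, distilled before use and handled in base-washed glassware because traces of acid polymerise it; the 4-hydroxy-2-pyrones 15 and 17 are drawn as their 4-hydroxy-2-oxo tautomers.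

**Route**

Step 1
Reactants: 1 olivetolic acid; 2 benzyl bromide
Product: 3 benzyl 2,4-dihydroxy-6-pentylbenzoate
Conditions: BnBr (1.05 equiv), KHCO3, DMF, rt
Reagents that add atoms: 2 benzyl bromide, BrCc1ccccc1
Why: Carboxylate O-alkylation (SN2 esterification), in which KHCO3 deprotonates only the carboxylic acid so that both phenols stay free, and room temperature avoids decarboxylation of the β-resorcylic acid.

Step 2
Reactants: 3 benzyl 2,4-dihydroxy-6-pentylbenzoate; 4 allyl bromide
Product: 5 benzyl 2-hydroxy-6-pentyl-4-(prop-2-en-1-yloxy)benzoate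
Conditions: allyl bromide (1.05 equiv), K2CO3, acetone, 40 °C
Reagents that add atoms: 4 allyl bromide, C=CCBr
Why: Williamson ether synthesis that should be selective for the 4-OH, because the 2-OH is held in a hydrogen bond to the ester carbonyl and is both less acidic and less accessible.

Step 3
Reactants: 5 benzyl 2-hydroxy-6-pentyl-4-(prop-2-en-1-yloxy)benzoate; 2 benzyl bromide
Product: 6 benzyl 2-(benzyloxy)-6-pentyl-4-(prop-2-en-1-yloxy)benzoate
Conditions: BnBr (1.3 equiv), K2CO3, DMF, 60 °C
Reagents that add atoms: 2 benzyl bromide, BrCc1ccccc1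
Why: Williamson ether synthesis under more forcing conditions alkylates the chelated phenol, which is the only acidic site left.

Step 4
Reactants: 6 benzyl 2-(benzyloxy)-6-pentyl-4-(prop-2-en-1-yloxy)benzoate
Product: 7 benzyl 2-(benzyloxy)-4-hydroxy-6-pentylbenzoate
Conditions: Pd(PPh3)4 (5 mol %), morpholine (5 equiv), THF, rt
Reagents that add atoms: none
Why: Tsuji–Trost deallylation, in which zerovalent palladium ionises the allyl aryl ether to a π-allyl complex that morpholine captures, freeing the 4-OH while the benzyl ether and benzyl ester are untouched.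

Step 5
Reactants: 8 Meldrum's acid; 9 butanoyl chloride
Product: 10 5-(1-hydroxybutylidene)-2,2-dimethyl-1,3-dioxane-4,6-dione (butanoyl Meldrum's acid)
Conditions: pyridine (2 equiv), CH2Cl2, 0 °C to rt; dilute HCl wash
Reagents that add atoms: 9 butanoyl chloride, CCCC(=O)Cl
Why: C-acylation of Meldrum's acid (Yonemitsu acylation), the standard entry to acyl Meldrum's acids, which are obtained as stable enols.

Step 6
Reactants: 7 benzyl 2-(benzyloxy)-4-hydroxy-6-pentylbenzoate; 10 butanoyl Meldrum's acid
Product: 12 benzyl 2-(benzyloxy)-4-[(3-oxohexanoyl)oxy]-6-pentylbenzoate, via butanoylketene 11 (not isolated)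
Conditions: 10 (1.3 equiv), toluene, 110 °C
Reagents that add atoms: 10 butanoyl Meldrum's acid, CCCC(O)=C1C(=O)OC(C)(C)OC1=O
Why: Thermal cycloreversion of the acyl Meldrum's acid releases acetone, CO2 and an acylketene, which the phenol traps under neutral conditions (acylketene acylation), so the future depside C–O bond is formed at an unhindered carbonyl.

Step 7
Reactants: 12 benzyl 2-(benzyloxy)-4-[(3-oxohexanoyl)oxy]-6-pentylbenzoate; 13 malonyl dichloride
Product: 15 benzyl 2-(benzyloxy)-4-[(4-hydroxy-2-oxo-6-propyl-2H-pyran-5-carbonyl)oxy]-6-pentylbenzoate, via C-acylated acid chloride 14 (not isolated)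
Conditions: malonyl dichloride (1.5 equiv), 1,2-dichloroethane, rt to 60 °C, slow N2 stream to carry off HCl, no base
Reagents that add atoms: 13 malonyl dichloride, O=C(Cl)CC(=O)Cl
Why: Malonyl dichloride pyrone annulation of a β-keto ester, in which C-acylation at the doubly activated methylene is followed by O-acylation of the ketone enol (6-exo-trig lactonisation), giving the 4-hydroxy-2-pyrone-5-carboxylate without any base or nucleophile that could attack the aryl ester.

Step 8
Reactants: 15 the 4-hydroxy-2-pyrone; 16 N-chlorosuccinimide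
Product: 17 benzyl 2-(benzyloxy)-4-[(3-chloro-4-hydroxy-2-oxo-6-propyl-2H-pyran-5-carbonyl)oxy]-6-pentylbenzoate
Conditions: NCS (1.0 equiv), MeCN, 0 °C to rt
Reagents that add atoms: 16 N-chlorosuccinimide, O=C1CCC(=O)N1Cl
Why: Electrophilic chlorination of a cyclic β-dicarbonyl enol, for which C3 is the only nucleophilic carbon of the 4-hydroxy-2-pyrone, so one equivalent of NCS should react there and not on the deactivated ring B.

Step 9
Reactants: 17 the 3-chloro-4-hydroxy-2-pyrone; 18 acetic anhydride
Product: 19 benzyl 4-[(4-acetoxy-3-chloro-2-oxo-6-propyl-2H-pyran-5-carbonyl)oxy]-2-(benzyloxy)-6-pentylbenzoate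
Conditions: Ac2O (1.2 equiv), pyridine (1.5 equiv), CH2Cl2, 0 °C
Reagents that add atoms: 18 acetic anhydride, CC(=O)OC(C)=O
Why: O-acylation of the acidic enol (a vinylogous carboxylic acid) gives the 4-acetoxy-2-pyrone, which removes the proton that would destroy the ketene acetal and makes the diene more electron-poor.

Step 10
Reactants: 19 the 4-acetoxy-3-chloro-2-pyrone; 20 1,1-dimethoxyethene
Product: 23 benzyl 4-[(2-acetoxy-3-chloro-4-methoxy-6-propylbenzoyl)oxy]-2-(benzyloxy)-6-pentylbenzoate, via bicyclic lactone adduct 21 (not isolated), via cyclohexadiene ketal 22 (not isolated)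
Conditions: 1,1-dimethoxyethene (5 equiv), toluene, sealed tube, 110 °C
Reagents that add atoms: 20 1,1-dimethoxyethene, C=C(OC)OC
Why: Inverse-electron-demand Diels–Alder reaction in which the pyrone, made electron-poor by the 5-ester, the 3-chlorine and the 4-acetoxy group, serves as the 4π partner and the ketene acetal as the 2π partner, giving the 2-oxabicyclo[2.2.2]octenone 21, which expels CO2 by retro-[4+2] to the diene ketal 22 and then loses methanol by β-elimination (H from the ring CH2, OMe from the neighbouring ketal carbon) to give the benzene ring. The closest known reaction is the conversion of 2-pyrone carboxylates, including ring-alkylated ones, and of 3-halo-2-pyrones into alkoxybenzoates by heating with 1,1-dialkoxyethenes. Ring A is closed by an intermolecular [4+2] cycloaddition across pyrone C3 and C6, so both new ring bonds (C3–C4 and C5–C6 of ring A) form in one addition, whether concerted and asynchronous or by way of a zwitterion that collapses to the same adduct. No stereocentre has to be controlled, since the two bridgehead centres of 21 arise as a racemate and are lost with CO2. The one selectivity needed is regiochemical, CH2 to pyrone C6 and acetal carbon to C3, and it is secured by polarity, because C6 is the β-position of the unsaturated 5-ester and the δ-position of the lactone carbonyl while CH2 is the nucleophilic end of the acetal, which places OMe para to the ester carbon and next to chlorine. The conditions are neutral and free of base, so the aryl ester should survive, and any acetate lost from 23 to the released methanol would only give the product of step 11 early.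

Step 11
Reactants: 23 the acetoxy depside
Product: 24 benzyl 2-(benzyloxy)-4-[(3-chloro-2-hydroxy-4-methoxy-6-propylbenzoyl)oxy]-6-pentylbenzoate
Conditions: pyrrolidine (2 equiv), CH2Cl2, 0 °C
Reagents that add atoms: none
Why: Aminolysis of an aryl acetate, in which the small acetyl carbonyl should be attacked far faster than the di-ortho-substituted aryl benzoate or the 2,6-disubstituted benzyl benzoate, so only the acetate is removed.

Step 12
Reactants: 24 the dibenzyl depside
Product: 25 4-[(3-chloro-2-hydroxy-4-methoxy-6-propylbenzoyl)oxy]-2-hydroxy-6-pentylbenzoic acid (target)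
Conditions: BCl3 (6 equiv), pentamethylbenzene (6 equiv), CH2Cl2, −78 to 0 °C; then MeOH/H2O
Reagents that add atoms: none
Why: Lewis-acid debenzylation with a cation scavenger, in which BCl3 activates the benzyl ether and the chelated benzyl ester, pentamethylbenzene captures the benzyl cations by Friedel–Crafts alkylation, and the aryl chloride, the depside ester and the non-chelating methyl ether para to the carbonyl should remain.

**Compound list**

1 | olivetolic acid (2,4-dihydroxy-6-pentylbenzoic acid) | CCCCCc1cc(O)cc(O)c1C(=O)O | starting material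
2 | benzyl bromide | BrCc1ccccc1 | starting material
3 | benzyl 2,4-dihydroxy-6-pentylbenzoate | CCCCCc1cc(O)cc(O)c1C(=O)OCc1ccccc1 | intermediate
4 | allyl bromide | C=CCBr | starting material
5 | benzyl 2-hydroxy-6-pentyl-4-(prop-2-en-1-yloxy)benzoate | CCCCCc1cc(OCC=C)cc(O)c1C(=O)OCc1ccccc1 | intermediate
6 | benzyl 2-(benzyloxy)-6-pentyl-4-(prop-2-en-1-yloxy)benzoate | CCCCCc1cc(OCC=C)cc(OCc2ccccc2)c1C(=O)OCc1ccccc1 | intermediate
7 | benzyl 2-(benzyloxy)-4-hydroxy-6-pentylbenzoate | CCCCCc1cc(O)cc(OCc2ccccc2)c1C(=O)OCc1ccccc1 | intermediate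
8 | Meldrum's acid (2,2-dimethyl-1,3-dioxane-4,6-dione) | CC1(C)OC(=O)CC(=O)O1 | starting material
9 | butanoyl chloride | CCCC(=O)Cl | starting material
10 | 5-(1-hydroxybutylidene)-2,2-dimethyl-1,3-dioxane-4,6-dione (butanoyl Meldrum's acid, enol form) | CCCC(O)=C1C(=O)OC(C)(C)OC1=O | intermediate
11 | butanoylketene (3-oxohex-1-en-1-one), not isolated | CCCC(=O)C=C=O | intermediate
12 | benzyl 2-(benzyloxy)-4-[(3-oxohexanoyl)oxy]-6-pentylbenzoate | CCCCCc1cc(OC(=O)CC(=O)CCC)cc(OCc2ccccc2)c1C(=O)OCc1ccccc1 | intermediate
13 | malonyl dichloride | O=C(Cl)CC(=O)Cl | starting material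
14 | benzyl 2-(benzyloxy)-4-{[2-(3-chloro-3-oxopropanoyl)-3-oxohexanoyl]oxy}-6-pentylbenzoate (enolisable tricarbonyl, no fixed configuration), not isolated | CCCCCc1cc(OC(=O)C(C(=O)CCC)C(=O)CC(=O)Cl)cc(OCc2ccccc2)c1C(=O)OCc1ccccc1 | intermediate
15 | benzyl 2-(benzyloxy)-4-[(4-hydroxy-2-oxo-6-propyl-2H-pyran-5-carbonyl)oxy]-6-pentylbenzoate | CCCCCc1cc(OC(=O)C2=C(CCC)OC(=O)C=C2O)cc(OCc2ccccc2)c1C(=O)OCc1ccccc1 | intermediate
16 | N-chlorosuccinimide | O=C1CCC(=O)N1Cl | starting material
17 | benzyl 2-(benzyloxy)-4-[(3-chloro-4-hydroxy-2-oxo-6-propyl-2H-pyran-5-carbonyl)oxy]-6-pentylbenzoate | CCCCCc1cc(OC(=O)C2=C(CCC)OC(=O)C(Cl)=C2O)cc(OCc2ccccc2)c1C(=O)OCc1ccccc1 | intermediate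
18 | acetic anhydride | CC(=O)OC(C)=O | starting material
19 | benzyl 4-[(4-acetoxy-3-chloro-2-oxo-6-propyl-2H-pyran-5-carbonyl)oxy]-2-(benzyloxy)-6-pentylbenzoate | CCCCCc1cc(OC(=O)C2=C(CCC)OC(=O)C(Cl)=C2OC(C)=O)cc(OCc2ccccc2)c1C(=O)OCc1ccccc1 | intermediate
20 | 1,1-dimethoxyethene | C=C(OC)OC | starting material
21 | benzyl 4-{[5-acetoxy-4-chloro-8,8-dimethoxy-3-oxo-1-propyl-2-oxabicyclo[2.2.2]oct-5-ene-6-carbonyl]oxy}-2-(benzyloxy)-6-pentylbenzoate (racemic, one enantiomer drawn; the bicycle allows only this relative configuration of the bridgeheads), not isolated | CCC[C@@]12CC(OC)(OC)[C@@](Cl)(C(=O)O1)C(OC(C)=O)=C2C(=O)Oc1cc(CCCCC)c(C(=O)OCc2ccccc2)c(OCc2ccccc2)c1 | intermediate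
22 | benzyl 4-{[6-acetoxy-5-chloro-4,4-dimethoxy-2-propylcyclohexa-1,5-diene-1-carbonyl]oxy}-2-(benzyloxy)-6-pentylbenzoate, not isolated | CCCC1=C(C(=O)Oc2cc(CCCCC)c(C(=O)OCc3ccccc3)c(OCc3ccccc3)c2)C(OC(C)=O)=C(Cl)C(OC)(OC)C1 | intermediate
23 | benzyl 4-[(2-acetoxy-3-chloro-4-methoxy-6-propylbenzoyl)oxy]-2-(benzyloxy)-6-pentylbenzoate | CCCCCc1cc(OC(=O)c2c(CCC)cc(OC)c(Cl)c2OC(C)=O)cc(OCc2ccccc2)c1C(=O)OCc1ccccc1 | intermediate
24 | benzyl 2-(benzyloxy)-4-[(3-chloro-2-hydroxy-4-methoxy-6-propylbenzoyl)oxy]-6-pentylbenzoate | CCCCCc1cc(OC(=O)c2c(CCC)cc(OC)c(Cl)c2O)cc(OCc2ccccc2)c1C(=O)OCc1ccccc1 | intermediate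
25 | 4-[(3-chloro-2-hydroxy-4-methoxy-6-propylbenzoyl)oxy]-2-hydroxy-6-pentylbenzoic acid | CCCCCc1cc(OC(=O)c2c(CCC)cc(OC)c(Cl)c2O)cc(O)c1C(=O)O | target

**Step count**

Total step count: 12.
Longest linear sequence: 11 steps from olivetolic acid (steps 1–4 and 6–12); step 5 is a one-step side branch.

**Steps most likely to fail**

Step 10. At a diene substituted on all four carbons the cycloaddition may be slow. Acetyl transfer from the enol acetate (a vinylogous mixed anhydride) to the acetal or to released methanol, or addition–elimination at pyrone C4, could then consume 19 before ring A forms. The fallback sets out from 17 and replaces the acyl group by a methyl ether that cannot be transferred and is removed later by chelation. O-Methylation (MeI, K2CO3, acetone) should give benzyl 2-(benzyloxy)-4-[(3-chloro-4-methoxy-2-oxo-6-propyl-2H-pyran-5-carbonyl)oxy]-6-pentylbenzoate F1. Heating F1 with 20 (toluene, 140 °C) should lead through the bicyclic lactone benzyl 2-(benzyloxy)-4-{[4-chloro-5,8,8-trimethoxy-3-oxo-1-propyl-2-oxabicyclo[2.2.2]oct-5-ene-6-carbonyl]oxy}-6-pentylbenzoate F2 and the diene ketal benzyl 2-(benzyloxy)-4-{[5-chloro-4,4,6-trimethoxy-2-propylcyclohexa-1,5-diene-1-carbonyl]oxy}-6-pentylbenzoate F3, neither isolated, to benzyl 2-(benzyloxy)-4-[(3-chloro-2,4-dimethoxy-6-propylbenzoyl)oxy]-6-pentylbenzoate F4. BCl3 with pentamethylbenzene (CH2Cl2, −78 °C to rt) is then expected to cleave the methyl ether ortho to the ester carbonyl by chelation together with both benzyl groups, leaving the para methyl ether, so the route is rejoined at the target 25.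

Step 7. O-Acylation of the enol, self-condensation of malonyl dichloride and HCl-induced breakdown of the aryl β-keto ester may outrun the C-acylation and ring closure. The fallback sets out from 12 and separates the two bond formations. Magnesium-chelate C-acylation with methyl 3-chloro-3-oxopropanoate (MgCl2, pyridine, CH2Cl2, 0 °C) should give benzyl 2-(benzyloxy)-4-{[2-(3-methoxy-3-oxopropanoyl)-3-oxohexanoyl]oxy}-6-pentylbenzoate F5. Warming F5 in toluene with catalytic p-toluenesulfonic acid should make the enol of the propyl ketone lactonise onto the methyl ester with loss of methanol, which returns the route to 15.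

Step 12. Cleavage of the benzyl ester may stay incomplete at the low temperature that protects the para methyl ether, and warming may start demethylation or acyl migration across the depside. The fallback sets out from 24 and uses reductive instead of Lewis-acid cleavage. Hydrogenolysis (H2, 1 atm, Pd/C, EtOAc, rt, stopped when two equivalents of H2 are taken up to avoid hydrodechlorination) should remove both benzyl groups as toluene and arrive at the target 25 without any new compound.

**Further compounds**

F1 | step 10 | benzyl 2-(benzyloxy)-4-[(3-chloro-4-methoxy-2-oxo-6-propyl-2H-pyran-5-carbonyl)oxy]-6-pentylbenzoate | CCCCCc1cc(OC(=O)C2=C(CCC)OC(=O)C(Cl)=C2OC)cc(OCc2ccccc2)c1C(=O)OCc1ccccc1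
F2 | step 10 | benzyl 2-(benzyloxy)-4-{[4-chloro-5,8,8-trimethoxy-3-oxo-1-propyl-2-oxabicyclo[2.2.2]oct-5-ene-6-carbonyl]oxy}-6-pentylbenzoate (racemic, one enantiomer drawn, not isolated) | CCC[C@@]12CC(OC)(OC)[C@@](Cl)(C(=O)O1)C(OC)=C2C(=O)Oc1cc(CCCCC)c(C(=O)OCc2ccccc2)c(OCc2ccccc2)c1
F3 | step 10 | benzyl 2-(benzyloxy)-4-{[5-chloro-4,4,6-trimethoxy-2-propylcyclohexa-1,5-diene-1-carbonyl]oxy}-6-pentylbenzoate (not isolated) | CCCC1=C(C(=O)Oc2cc(CCCCC)c(C(=O)OCc3ccccc3)c(OCc3ccccc3)c2)C(OC)=C(Cl)C(OC)(OC)C1
F4 | step 10 | benzyl 2-(benzyloxy)-4-[(3-chloro-2,4-dimethoxy-6-propylbenzoyl)oxy]-6-pentylbenzoate | CCCCCc1cc(OC(=O)c2c(CCC)cc(OC)c(Cl)c2OC)cc(OCc2ccccc2)c1C(=O)OCc1ccccc1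
F5 | step 7 | benzyl 2-(benzyloxy)-4-{[2-(3-methoxy-3-oxopropanoyl)-3-oxohexanoyl]oxy}-6-pentylbenzoate | CCCCCc1cc(OC(=O)C(C(=O)CCC)C(=O)CC(=O)OC)cc(OCc2ccccc2)c1C(=O)OCc1ccccc1
F0 | step 12 | none | none
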